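**Plan**

- The target is an achiral flavone (ring A: 5,8-dimethoxy-7-hydroxy; ring B: 3′,5′-dihydroxy-4′-methoxy), so no stereocentre has to be set.
- Retrosynthesis: the three phenols are carried as benzyl ethers; the C7–O bond is cut back to C7–Br; ring C is opened at O1–C8a to a 1-(2,4-dibromoaryl)-3-aryl-1,3-diketone; the diketone is cut at C2–C3 into a ring-A methyl ketone and a ring-B benzoate; the C4–C4a bond is cut to a lithiated dibromoarene.
- Enabling feature: on ring A the ring oxygen at C8a and the hydroxyl oxygen at C7 sit on the two carbons either side of the C8 methoxyl (meta to each other). These are the positions of the two equivalent bromines of 1,3-dibromo-2,5-dimethoxybenzene, so one bromide serves the O1–C8a closure and the other the C7–O bond.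
- Forward: rings A and B are bought as benzenes and joined through the three-carbon chain (aryllithium acetylation, then Claisen condensation). Ring C, the only ring formed, closes by copper-catalysed enolate O-arylation, which also tells the two bromines apart.
- The surviving C7 bromide is exchanged for benzyloxy, and one hydrogenolysis frees all three phenols.

Key step: step 6

Remark: ring positions of all chromenone compounds are given in flavone numbering, and the 1,3-diketone is drawn in its diketo form although it should exist mainly as the chelated enol.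

**Route**

Step 1
Reactants: 1 4-methoxyphenol
Product: 2 2,6-dibromo-4-methoxyphenol
Conditions: Br2 (2.1 equiv), CH2Cl2, 0 °C → rt
Reagents that add atoms: bromine, BrBr
Why: Electrophilic aromatic bromination, in which the free hydroxyl is the strongest donor and its para position is blocked by the methoxyl, so both bromines should enter ortho to OH.

Step 2
Reactants: 2 2,6-dibromo-4-methoxyphenol
Product: 3 1,3-dibromo-2,5-dimethoxybenzene
Conditions: MeI (1.5 equiv), K2CO3 (2 equiv), DMF, rt
Reagents that add atoms: iodomethane, CI
Why: Williamson ether synthesis, in which the acidic 2,6-dibromophenol is deprotonated by carbonate and methylated on oxygen by SN2 to give the symmetric dibromoarene.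

Step 3
Reactants: 3 1,3-dibromo-2,5-dimethoxybenzene
Product: 5 1-(2,4-dibromo-3,6-dimethoxyphenyl)ethan-1-one, via aryllithium 4 (not isolated)
Conditions: LiN(iPr)2 (LDA, 1.15 equiv), THF, −78 °C, 1 h; then MeC(O)N(OMe)Me (1.5 equiv), −78 → 0 °C; sat. aq. NH4Cl
Reagents that add atoms: N-methoxy-N-methylacetamide, CC(=O)N(C)OC
Why: Directed ortho-lithiation followed by Weinreb ketone synthesis: the two ring C–H bonds of 3 are equivalent and each is acidified by a flanking bromine and methoxyl, the amide base deprotonates without bromine–lithium exchange, the ortho-bromoaryllithium 4 should be stable at −78 °C, and the N-methoxy-N-methylamide delivers a single acetyl group.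

Step 4
Reactants: 6 methyl 3,5-dihydroxy-4-methoxybenzoate
Product: 7 methyl 3,5-bis(benzyloxy)-4-methoxybenzoate
Conditions: BnBr (2.3 equiv), K2CO3 (3 equiv), DMF, 60 °C
Reagents that add atoms: benzyl bromide, BrCc1ccccc1
Why: Williamson ether synthesis, in which both phenols are benzylated by SN2 under carbonate while the methyl ester is left untouched.

Step 5
Reactants: 5 1-(2,4-dibromo-3,6-dimethoxyphenyl)ethan-1-one; 7 methyl 3,5-bis(benzyloxy)-4-methoxybenzoate
Product: 8 1-[3,5-bis(benzyloxy)-4-methoxyphenyl]-3-(2,4-dibromo-3,6-dimethoxyphenyl)propane-1,3-dione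
Conditions: NaH (2.5 equiv), THF, 0 °C → 65 °C; then 1 M aq. HCl
Reagents that add atoms: none
Why: Crossed Claisen condensation, in which 5 is the only enolisable partner and 7 the only acyl donor, the doubly ortho-substituted ketone carbonyl is too hindered for self-aldol addition, and deprotonation of the product diketone by the second equivalent of NaH drives the condensation forward.

Step 6
Reactants: 8 1-[3,5-bis(benzyloxy)-4-methoxyphenyl]-3-(2,4-dibromo-3,6-dimethoxyphenyl)propane-1,3-dione
Product: 10 2-[3,5-bis(benzyloxy)-4-methoxyphenyl]-7-bromo-5,8-dimethoxy-4H-chromen-4-one, via potassium enolate 9 (not isolated)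
Conditions: CuI (10 mol %), K2CO3 (2 equiv), DMF, 100 °C, argon
Reagents that add atoms: none
Why: K2CO3 converts 8 into the chelating enolate 9, which binds monovalent copper through both oxygens and so holds the metal beside the C–Br bond ortho to the ketone; oxidative addition there gives a trivalent copper aryl, and C–O reductive elimination joins the enolate oxygen on the future C2 to C8a (a copper-free addition–elimination, activated by the ortho carbonyl, would lead to the same bond). The closest known reaction type is the copper- or base-mediated cyclisation of 1-(2-haloaryl)-1,3-diketones to flavones, an intramolecular Ullmann-type O-arylation. Ring C closes as a six-membered ring by reductive elimination from a seven-membered oxa-cupracycle; in the addition–elimination picture the attack at C8a is a 6-endo-trig conjugate addition onto the C4(=O)–C4a=C8a unit of the arene followed by loss of bromide. No stereocentre is formed. The selectivity needed is between the two bromines and between O- and C-arylation: only the bromine ortho to the ketone lies within reach of the tethered enolate oxygen and is activated by the adjacent carbonyl, the para bromine has no intramolecular partner and meets no external nucleophile, and attack through the central carbon or the other oxygen would require a four-membered ring. The bromide left at C7 is therefore the handle for the last oxygen.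

Step 7
Reactants: 10 2-[3,5-bis(benzyloxy)-4-methoxyphenyl]-7-bromo-5,8-dimethoxy-4H-chromen-4-one
Product: 11 7-(benzyloxy)-2-[3,5-bis(benzyloxy)-4-methoxyphenyl]-5,8-dimethoxy-4H-chromen-4-one
Conditions: BnOH (2 equiv), [Pd(allyl)Cl]2 (1 mol %), RockPhos (3 mol %), Cs2CO3 (1.5 equiv), toluene, 90 °C
Reagents that add atoms: benzyl alcohol, OCc1ccccc1
Why: Palladium-catalysed C–O cross-coupling of an aryl bromide with a primary alcohol (Buchwald–Hartwig etherification), in which zerovalent palladium should insert readily into the C7–Br bond para to the C4 carbonyl and the bulky biaryl phosphine favours C–O reductive elimination over β-hydride elimination, so that the 7-oxygen arrives under the same protecting group as the ring-B phenols.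

Step 8
Reactants: 11 7-(benzyloxy)-2-[3,5-bis(benzyloxy)-4-methoxyphenyl]-5,8-dimethoxy-4H-chromen-4-one
Product: 12 2-(3,5-dihydroxy-4-methoxyphenyl)-7-hydroxy-5,8-dimethoxy-4H-chromen-4-one
Conditions: H2 (1 atm), 10% Pd/C, EtOAc–MeOH (1:1), rt
Reagents that add atoms: none
Why: Catalytic hydrogenolysis of benzyl aryl ethers should cleave all three O–CH2Ph bonds at ambient pressure, while the methyl ethers and the vinylogous-ester C2=C3 bond of the flavone are expected to survive these mild conditions.

**Compound list**

1 | 4-methoxyphenol | COc1ccc(O)cc1 | starting material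
2 | 2,6-dibromo-4-methoxyphenol | COc1cc(Br)c(O)c(Br)c1 | intermediate
3 | 1,3-dibromo-2,5-dimethoxybenzene | COc1cc(Br)c(OC)c(Br)c1 | intermediate
4 | (2,4-dibromo-3,6-dimethoxyphenyl)lithium | [Li]c1c(Br)c(OC)c(Br)cc1OC | intermediate
5 | 1-(2,4-dibromo-3,6-dimethoxyphenyl)ethan-1-one | CC(=O)c1c(Br)c(OC)c(Br)cc1OC | intermediate
6 | methyl 3,5-dihydroxy-4-methoxybenzoate | COC(=O)c1cc(O)c(OC)c(O)c1 | starting material
7 | methyl 3,5-bis(benzyloxy)-4-methoxybenzoate | COC(=O)c1cc(OCc2ccccc2)c(OC)c(OCc2ccccc2)c1 | intermediate
8 | 1-[3,5-bis(benzyloxy)-4-methoxyphenyl]-3-(2,4-dibromo-3,6-dimethoxyphenyl)propane-1,3-dione | COc1cc(Br)c(OC)c(Br)c1C(=O)CC(=O)c1cc(OCc2ccccc2)c(OC)c(OCc2ccccc2)c1 | intermediate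
9 | potassium (Z)-1-[3,5-bis(benzyloxy)-4-methoxyphenyl]-3-(2,4-dibromo-3,6-dimethoxyphenyl)-3-oxoprop-1-en-1-olate | [K+].[O-]/C(=C\C(=O)c1c(Br)c(OC)c(Br)cc1OC)c1cc(OCc2ccccc2)c(OC)c(OCc2ccccc2)c1 | intermediate
10 | 2-[3,5-bis(benzyloxy)-4-methoxyphenyl]-7-bromo-5,8-dimethoxy-4H-chromen-4-one | COc1c(OCc2ccccc2)cc(-c2cc(=O)c3c(OC)cc(Br)c(OC)c3o2)cc1OCc1ccccc1 | intermediate
11 | 7-(benzyloxy)-2-[3,5-bis(benzyloxy)-4-methoxyphenyl]-5,8-dimethoxy-4H-chromen-4-one | COc1c(OCc2ccccc2)cc(-c2cc(=O)c3c(OC)cc(OCc4ccccc4)c(OC)c3o2)cc1OCc1ccccc1 | intermediate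
12 | 2-(3,5-dihydroxy-4-methoxyphenyl)-7-hydroxy-5,8-dimethoxy-4H-chromen-4-one | COc1c(O)cc(-c2cc(=O)c3c(OC)cc(O)c(OC)c3o2)cc1O | target

**Step count**

Total: 8 steps. Longest linear sequence: 7 steps (steps 1, 2, 3, 5, 6, 7, 8, from 4-methoxyphenol); the ring-B branch contributes step 4.

**Steps most likely to fail, with fallbacks**

Step 3. The ortho-bromoaryllithium may lose lithium bromide to an aryne or scramble halogen with unreacted 3. The hindered aryllithium may also deprotonate the acetamide instead of adding to it, which would return the arene. The fallback replaces deprotonation by electrophilic substitution and sets out from 3. Rieche formylation (Cl2CHOMe, TiCl4, CH2Cl2, 0 °C) at the same methoxyl-activated C–H should give 2,4-dibromo-3,6-dimethoxybenzaldehyde F1. Addition of MeMgBr (THF, 0 °C) should give racemic 1-(2,4-dibromo-3,6-dimethoxyphenyl)ethan-1-ol F2. Oxidation with Dess–Martin periodinane (CH2Cl2, rt) rejoins the route at 5.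

Step 6. Closure at the doubly ortho-substituted C8a may be slow, which leaves time for intermolecular Ullmann coupling or reduction at the second bromide, or for displacement of the activated C7 bromide by dimethylamine released from hot DMF. The fallback closes ring C at O1–C2 by cyclodehydration instead and sets out from 3, using 7 as well. One-flask mono bromine–lithium exchange (n-BuLi, 1.0 equiv, THF, −78 °C), borylation with B(OMe)3 and oxidation (H2O2, NaOH) should give 3-bromo-2,5-dimethoxyphenol F3. Ortho-acetylation under Fries-type conditions (AcOH, BF3·OEt2, 80 °C) should give the chelated 1-(4-bromo-2-hydroxy-3,6-dimethoxyphenyl)ethan-1-one F4. Claisen condensation of F4 with ester 7 (LiN(SiMe3)2, 4 equiv, THF, −78 °C → rt), a Baker–Venkataraman-type entry, should give 1-[3,5-bis(benzyloxy)-4-methoxyphenyl]-3-(4-bromo-2-hydroxy-3,6-dimethoxyphenyl)propane-1,3-dione F5. Acid-catalysed cyclodehydration (TsOH, toluene, reflux) rejoins the route at 10.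

Step 7. β-Hydride elimination from the palladium benzyloxide may reduce the C7–Br bond to C7–H, and benzyloxide may add to C2 and open the pyranone. The fallback builds the C7–O bond through boron and sets out from 10. Miyaura borylation (Pd(dppf)Cl2, bis(pinacolato)diboron, KOAc, dioxane, 90 °C) should give 2-[3,5-bis(benzyloxy)-4-methoxyphenyl]-5,8-dimethoxy-7-(4,4,5,5-tetramethyl-1,3,2-dioxaborolan-2-yl)-4H-chromen-4-one F6. Mild oxidation (NaBO3·4H2O, THF–H2O, rt) should give 2-[3,5-bis(benzyloxy)-4-methoxyphenyl]-7-hydroxy-5,8-dimethoxy-4H-chromen-4-one F7. Hydrogenolysis of its two benzyl ethers (H2, 10% Pd/C, EtOAc–MeOH, rt) arrives directly at 12.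

Further compounds
F1 | step 3 | 2,4-dibromo-3,6-dimethoxybenzaldehyde | O=Cc1c(Br)c(OC)c(Br)cc1OC
F2 | step 3 | racemic 1-(2,4-dibromo-3,6-dimethoxyphenyl)ethan-1-ol | CC(O)c1c(Br)c(OC)c(Br)cc1OC
F3 | step 6 | 3-bromo-2,5-dimethoxyphenol | COc1cc(O)c(OC)c(Br)c1
F4 | step 6 | 1-(4-bromo-2-hydroxy-3,6-dimethoxyphenyl)ethan-1-one | CC(=O)c1c(O)c(OC)c(Br)cc1OC
F5 | step 6 | 1-[3,5-bis(benzyloxy)-4-methoxyphenyl]-3-(4-bromo-2-hydroxy-3,6-dimethoxyphenyl)propane-1,3-dione | COc1cc(Br)c(OC)c(O)c1C(=O)CC(=O)c1cc(OCc2ccccc2)c(OC)c(OCc2ccccc2)c1
F6 | step 7 | 2-[3,5-bis(benzyloxy)-4-methoxyphenyl]-5,8-dimethoxy-7-(4,4,5,5-tetramethyl-1,3,2-dioxaborolan-2-yl)-4H-chromen-4-one | COc1c(OCc2ccccc2)cc(-c2cc(=O)c3c(OC)cc(B4OC(C)(C)C(C)(C)O4)c(OC)c3o2)cc1OCc1ccccc1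
F7 | step 7 | 2-[3,5-bis(benzyloxy)-4-methoxyphenyl]-7-hydroxy-5,8-dimethoxy-4H-chromen-4-one | COc1c(OCc2ccccc2)cc(-c2cc(=O)c3c(OC)cc(O)c(OC)c3o2)cc1OCc1ccccc1
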